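- alder: left-handed substrate 1 M; right-handed substrate 1 M; coupling partner 1.5 M; free catalyst 1.5 mM; run made earlier
- flask: left-handed substrate 1.5 M; coupling partner 1.50 M; free catalyst 1.5 mM; right-handed substrate 1.5 M
- alder (time / min: left-handed product / %): 0.333: 12; 1.00: 28; 1.50: 32; 2.50: 34; 4.00: 37; 5.00: 41

(standard deviation of a reading: 2 percentage points)
- free catalyst is single-handed; left-handed substrate and right-handed substrate are mirror images of each other, charged as a racemate, each of them at the stated concentration
- no earlier run changes the charge of coupling partner; that part of a forecast is a guess
- apparent order in coupling partner when 30 % of the left-handed substrate and right-handed substrate together are converted (percent change of the rate of making left-handed product for one percent more coupling partner charged)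

- The coupling partner is the reagent I keep a balance for, because its charge in this flask is smaller than the two substrates together, which makes it the limiting reagent.
- I assume that each substrate molecule converted takes one partner, so reaching 30 % conversion in this flask takes 0.900 M and leaves 0.600 M.
- In this balance, at a fixed conversion, any extra partner charged lands wholly on what is left. The charge over the partner left at the mark, 2.50, is what I call the partner leverage.
- If the rate is first order in c partner, no partner is lost elsewhere and the free catalyst at the mark does not change with the charge, the leverage is the order asked, and I take it as the lower end of my bracket, which is an estimate.
- The alder run has the same partner charge and holds 0.820 M of left-handed product at 5.00 min, so a side loss there took at most 0.680 M.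
- Spread evenly, that loss comes to 0.204 M by 1.50 min, the first alder reading past the mark. Carrying this over to this flask gives a leverage of 3.79, the upper end of my bracket, which is an even-spread estimate and not a strict limit.
- The forecast gives 0.6, below my bracket, and says “No run varies the partner, so the order is a guess”.

    coupling partner + free catalyst + left-handed substrate → free catalyst + left-handed product (k = 8.00 M⁻² s⁻¹)
    coupling partner + free catalyst + right-handed substrate → free catalyst + right-handed product (k = 0.0610 M⁻² s⁻¹)
    coupling partner → decomposed reagent (k = 0.00180 s⁻¹)
    2 free catalyst → spent catalyst (k = 0.980 M⁻¹ s⁻¹)

- This flask gives 4.0, just above my upper estimate and 1.59 times the leverage. By 0.800 min it already holds 0.0904 M of decomposed reagent, with 50.2 % of the partner charge left. On the alder charge, the same balance leaves 0.900 M at the mark, a partner leverage of 1.67.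

The numbers in the tables are simulated from invented constants; noise was put on by code.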